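I cannot read the quenched substrate in these runs: the tables hold starting material, target and isomer of the product, so I must reach it through what is missing.

| flask | starting material | partner | second substrate | protic impurity | remark | time |
|---|---|---|---|---|---|---|
| ash | 42 mM | 2.5 equiv | 0.28 equiv | 21 mM | run made earlier |  |
| alder | 42 mM | 2.5 equiv | 0.44 equiv | 21 mM | run made earlier |  |
| larch | 84 mM | 2.5 equiv | 0.20 equiv | 21 mM | run made earlier |  |
| flask | 42 mM | 2.50 equiv | 0.200 equiv | 21.0 mM |  | 12 d |

| run | time / d | starting material / % | target / % | isomer of the product / % |
|---|---|---|---|---|
| ash | 0.625 | 0.4 | 55.2 | 27.3 |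
| ash | 1.67 | 0 | 55.1 | 27.5 |
| ash | 3.00 | 0.4 | 55.1 | 27.6 |
| ash | 5.00 | 0.4 | 55.0 | 26.9 |
| ash | 8.00 | 0 | 55.4 | 27.1 |
| ash | 10.0 | 0 | 55.2 | 26.4 |
| alder | 1.67 | 0.2 | 51.0 | 25.9 |
| alder | 3.00 | 0 | 51.4 | 24.9 |
| alder | 5.00 | 0 | 51.1 | 25.2 |
| alder | 6.00 | 0 | 51.1 | 25.5 |
| alder | 8.00 | 0 | 51.1 | 25.1 |
| alder | 10.0 | 0 | 51.5 | 25.6 |
| larch | 2.08 | 0.1 | 59.3 | 28.8 |
| larch | 4.00 | 0 | 59.2 | 29.1 |
| larch | 6.00 | 0.2 | 59.5 | 29.2 |
| larch | 8.00 | 0.2 | 59.4 | 29.3 |
| larch | 10.0 | 0.2 | 59.1 | 29.1 |

(each reading ± 0.3 percentage points)

- steps that have been proposed: second substrate + partner -> second product; target <-> isomer of the product; starting material + second substrate -> cross product; starting material + partner -> target; starting material + protic impurity -> quenched substrate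
- the reaction counts as stopped when no species that holds the starting material changes by six tenths of a point or more over the second half of the time

* at 12 d, what has stopped the reaction, if anything has (the partner has run out first / all of the starting material has reacted / it is still moving / forward and back rates have come level)
* share of the starting material used up at 12 d
* target at 12 d, in percent of the starting material charged
* isomer of the product at 12 d, in percent of the starting material charged

In the ash run starting material reads 0% at 1.67 d, so each run is a finished contest for it. I want two rates, capture by the partner, going with c(partner), and capture by the protic impurity, going with c(protic impurity). The second substrate must first be taken out. At that time the ash run has lost 17.4% and the alder run 23.1%, so I run the line through both back to a zero charge of second substrate and read 7.42%, with the scatter of the readings in it. Dividing that intercept by what remains gives quenched substrate per target plus isomer. Multiplying by c(partner)/c(protic impurity) as charged gives 0.401, my capture ratio: quenched substrate per target plus isomer, scaled by the charged c(partner)/c(protic impurity). It is an effective selectivity factor reckoned on charges, not a ratio of rate constants, since both concentrations move during a run. For the flask I therefore expect 0.0802 quenched substrate per target plus isomer.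

The forecast gives all of the starting material has reacted, 100% conversion, target 57.3% and isomer 28.3%, reasoning that “the reaction ended by consuming it”. Its impurity speed of 0.23 differs from my capture ratio.

The flask gives all of the starting material has reacted, 100% conversion, target 57.3% and isomer 28.1%.

    second substrate + partner → second product (k = 16.0 /M/h)
    target ⇌ isomer of the product (K = 0.490, k = 0.340 /h)
    starting material + second substrate → cross product (k = 31.0 /M/h)
    starting material + partner → target (k = 5.70 /M/h)
    starting material + protic impurity → quenched substrate (k = 1.90 /M/h)

In the flask, quenched substrate per target plus isomer comes to 0.0799. A neighbouring flask has 10 mM of starting material with the partner at the equivalents of the recipe, and there the protic impurity stands at 2.10 equiv and the partner at 25.0 mM. The capture ratio then gives 0.337 for the neighbouring flask, which shows 0.326. At 12.0 d the neighbouring flask holds target 46.8%, isomer 22.9% and quenched substrate 22.7%.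

All runs are simulated with made-up constants, noise included.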